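The readings were generated by integration on assumed constants, noise included.

**Reading time.** Read at 2.0 h, a flask's target is what has survived its own loss, minus nothing and plus whatever late feed still arrives. One molecule of target faces a fork: stay or leave.

| flask | starting material | free catalyst | remark | time |
|---|---|---|---|---|
| Sunday's | 0.14 M | 1.4 mM | run made earlier |  |
| Monday's | 0.22 M | 1.4 mM | run made earlier |  |
| flask | 0.29 M | 1.4 mM |  | 2.0 h |

| run | time / h | target / % |
|---|---|---|
| Sunday's | 0.417 | 40.0 |
| Sunday's | 0.833 | 24.8 |
| Sunday's | 1.33 | 12.0 |
| Sunday's | 1.50 | 8.9 |
| Sunday's | 2.00 | 3.3 |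
| Sunday's | 2.50 | 1.1 |
| Monday's | 0.167 | 35.6 |
| Monday's | 0.500 | 34.3 |
| Monday's | 0.833 | 23.7 |
| Monday's | 1.33 | 13.0 |
| Monday's | 2.00 | 4.6 |
| Monday's | 2.50 | 1.5 |

(standard deviation of a reading: 0.3 percentage points)

1. amount of target in percent of the starting material charged, at 12 min, 40 min, 80 min and 2.0 h

- the earlier runs were read with a standard deviation of 0.3 percentage points
- a reading or a percentage of target counts all its forms, free or not

**Loss constant.** Monday's last two readings are taken as pure loss and give 2.24 h⁻¹. This is λ, the loss constant, the chance per hour that a molecule of target leaves. Sunday's last two give a similar 2.20 h⁻¹, though a reading of 1.1% carries a scatter of 0.3 percentage points.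

**Refill share.** Earlier falls are slower, so something refills the target. With r the fall constant between two readings, the refill share is f = 1 − r/λ. From 80 min to 2.0 h, f is 14.0% on Sunday and 30.8% on Monday, higher at the larger charge.

**This flask.** Straight lines in the charge carry f to 45.5% and the 80 min reading to 13.9%. Falling at λ reduced by that refill, the target reaches 6.15% at 2.0 h.

**Weak link.** The line for f rests on two noisy shares. The 2.0 h readings, laid directly on a line in the charge, give 5.74%, so this reckoning commits to about 6.15% or slightly less.

**Forecast.** The forecast, noting that the target's “decay speeds up as it thins out”, gives 34%, 30%, 16.5% and 6.7%. It stands above this reckoning at 80 min and at 2.0 h.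

**Result.** The flask gives 35.9%, 27.0%, 13.6% and 5.73%, so the forecast holds within its margin.

    starting material + free catalyst → catalyst intermediate (k = 0.930 M⁻¹ s⁻¹)
    target → over-reaction product (k = 6.60 × 10⁻⁴ s⁻¹)
    free catalyst + target ⇌ idle complex (K = 27.0 M⁻¹, k = 0.0160 M⁻¹ s⁻¹)
    catalyst intermediate → free catalyst + target (k = 1.00 s⁻¹)

**Where it went.** From 80 min to 2.0 h this flask's target falls at 1.30 h⁻¹, which against λ means a refill share of 42.1%. At 2.0 h free target is made at 0.358 of the rate at which it is used up, each step taken net and its passing into other forms counted as use. The target stands this low because it passes on into over-reaction product: the same run without that step holds 86.8% of target at 2.0 h, against 5.73%.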